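The numbers in the tables are simulated with made-up constants; noise was put on by code.

- Slowness is what you count here: in the epsilon run substrate is down to 2.5 % at 0.500 d, yet target stands at 27.6 % and keeps climbing, so material waits in an unread store, an intermediate.

| flask | substrate | reagent | remark | time |
|---|---|---|---|---|
| zeta | 0.032 M | 0.0384 M | run made earlier |  |
| epsilon | 0.032 M | 0.054 M | run made earlier |  |
| beta | 0.032 M | 0.084 M | run made earlier |  |
| theta | 0.048 M | 0.0384 M | run made earlier |  |
| winter | 0.032 M | 0.0384 M (fed, over 40 h) | all else is in the flask from the start; the feed brings no volume worth counting | 2.5 d |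
| autumn | 0.032 M (fed, over 40 h) | 0.0384 M | all else is in the flask from the start; the feed brings no volume worth counting | 2.5 d |
| noon | 0.032 M | 0.0384 M | everything together at the start | 2.5 d |

| run | time / d | target / % | substrate / % |
|---|---|---|---|
| zeta | 0.333 | 15.6 | 10.2 |
| zeta | 0.833 | 34.9 | 3.4 |
| zeta | 1.67 | 46.1 | 1.4 |
| zeta | 2.50 | 49.5 | 0.7 |
| epsilon | 0.250 | 14.2 | 6.5 |
| epsilon | 0.500 | 27.6 | 2.5 |
| epsilon | 1.25 | 45.1 | 0.2 |
| epsilon | 3.00 | 50.9 | 0 |
| beta | 0.833 | 41.1 | 0 |
| beta | 1.67 | 50.7 | 0.1 |
| beta | 2.50 | 51.5 | 0 |
| beta | 3.00 | 50.6 | 0.6 |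
| theta | 0.250 | 10.2 | 23.6 |
| theta | 0.500 | 20.7 | 13.7 |
| theta | 1.25 | 36.4 | 9.7 |
| theta | 3.00 | 40.3 | 9.6 |

(each reading ± 0.5 percentage points)

- the best flask by amount of target, in percent of the substrate charged; "all alike" if 1.5 percentage points covers them all (winter / autumn / noon / all alike)
- amount of target at the end, in percent of the substrate charged, winter
- amount of target at the end, in percent of the substrate charged, autumn
- amount of target at the end, in percent of the substrate charged, noon



- Between 0.500 d and 1.25 d the epsilon gap to its last reading shrinks from 23 percentage points to 5.8 points, which reads as 0.374 d: this is the catch-up half-life, a relaxation half-life, the time for target's gap to its level to fall by a factor of two.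
- Noon repeats zeta, so I draw its curve from there. In zeta target reads 15.6 % at 0.333 d, bends near 0.833 d as substrate reaches 3.4 %, and reads 49.5 % at 2.50 d.
- By my reckoning, target in winter and in autumn trails the steady feed by one lifetime, 0.540 d, and each of these flasks then has 2.23 half-lives left, more than one. My reckoned shortfall is therefore 6.90 % of the level.
- Taking beta's reading of 51.5 % at 2.50 d as the level, I put autumn near 47.9 %. Taking theta's substrate-rich reading of 40.3 % at 3.00 d as the level, I put winter near 37.5 %.
- The forecast says noon wins, with winter 41 %, autumn 47 % and noon 49.5 %, noting “Feeding ends at 1.67 d, leaving only 0.83 d for the intermediate to convert”. Its autumn stands below my autumn, and its winter above my winter.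
- The flasks give noon as best, with winter 41.0 %, autumn 44.7 % and noon 49.3 %.

    target ⇌ isomer of the product (K = 4.30, k = 0.00240 h⁻¹)
    substrate ⇌ dormant form (K = 1.10, k = 0.0520 h⁻¹)
    intermediate ⇌ target (K = 1.30, k = 0.0440 h⁻¹)
    substrate + reagent → intermediate + by-product (k = 13.0 M⁻¹ h⁻¹)

- Autumn's target climbs from 30.8 % at the end of its feed to 44.7 %, 3.2 points under my reckoning, with 11.5 % of substrate still present when feeding stopped. Now cut noon's reagent to 0.023 M, with the same time, 6.69 of my half-lives. At one reagent per substrate that charge equals 71.9 % of the substrate, so beta's reading gives 37.0 %. Reagent is the limiting reagent there, with 0.785 % of its charge left, and the neighbour ends at 36.7 %, below winter's 41.0 %.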